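## Retrosynthetic overview

1. The last skeletal event is a biomimetic, macrocyclising intramolecular Diels–Alder reaction of a 3-acyl-5-methylidene tetronate onto the terminal (E,E)-diene. It closes the 19-membered carbocycle and the spiro-cyclohexene together and sets C3, C23 and C25 in one step, replacing the usual intermolecular cycloaddition plus separate macrocyclisation.
2. The cycloaddition precursor is cut at C6–C7 (Stille coupling of a trienylstannane with an iodoalkene) and at C20–C21 (3-lithiated methylidene tetronate plus thiolane aldehyde, then oxidation).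
3. The thiolane is the first ring made: organocatalytic Michael addition of a chain aldehyde to an S-trityl nitroallyl sulfide (C16), acid-triggered O,S-acetal ring closure, thionium alkylation with a glycolate ketene acetal (C17), Nef reaction and equilibration (C19).
4. The chain aldehyde comes from a Julia–Kocienski union (C12=C13) of a C7–C12 sulfone (C10 by asymmetric propargylation) with a C13–C17 aldehyde that carries C15 from the chiral pool.
5. Ring order: thiolane, then the preformed tetronate is attached, then cyclohexene and macrocycle simultaneously.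

Atom labels used in the Why lines: cyclohexene C1(Me)=C2–C3–C23(spiro)–C24–C25(Me); chain C4–C15 (dienes C5=C6–C7=C8, carbinol C10, olefin C12=C13, methyl-bearing C15); thiolane C16–C17–S–C18–C19; ketone C20; tetronate C21–C22(OH)–C23 with lactone C26; keto acid C27–C28. Thiolane locants in names: S1, C2 (= C17), C3 (= C16), C4 (= C19), C5 (= C18).

Abbreviations in names: R1 = (2S,4E,7R,9E)-7-[(tert-butyldiphenylsilyl)oxy]-10-iododeca-4,9-dien-2-yl; R2 = (2S,4E,7R,9E,11E,14E,16E)-7-[(tert-butyldiphenylsilyl)oxy]-16-methyloctadeca-4,9,11,14,16-pentaen-2-yl.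

Assumption: (S)-methyl hydrogen 3-methylglutarate is taken as purchasable (otherwise one step from 3-methylglutaric anhydride by alkaloid-mediated methanolysis).

## Route

Step 1
Reactants: 1 (E)-2-methylbut-2-enal; 2 vinylmagnesium bromide
Product: 4 (E)-4-methylhexa-1,4-dien-3-yl methyl carbonate (racemic), via magnesium alkoxide 3 (not isolated)
Conditions: THF, −78 → 0 °C; then ClCO2Me, 0 → 20 °C
Reagents that add atoms: methyl chloroformate, COC(Cl)=O
Why: 1,2-Addition of the Grignard reagent to the enal and O-acylation of the alkoxide in the same flask give a doubly allylic carbonate whose carbinol centre is destroyed in step 2, so it is made racemic.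

Step 2
Reactants: 4 (E)-4-methylhexa-1,4-dien-3-yl methyl carbonate; 5 (E)-1,2-bis(tributylstannyl)ethene
Product: 6 tributyl[(1E,4E,6E)-6-methylocta-1,4,6-trien-1-yl]stannane
Conditions: Pd2(dba)3 (2.5 mol %), 5 (3 equiv), DMF, 20 °C
Reagents that add atoms: none
Why: Allyl–alkenyl Stille coupling after Tsuji–Trost ionisation: zerovalent palladium ionises the carbonate with loss of CO2 to a syn η3-pentadienyl complex, the liberated methoxide assists tin-to-palladium transfer of one alkenyl group of the excess distannane, and coupling at the unsubstituted terminus gives the linear skipped triene with the new C2=C3 olefin E.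

Step 3
Reactants: 7 4-methoxyfuran-2(5H)-one; 8 formaldehyde
Product: 10 5-(hydroxymethyl)-4-methoxyfuran-2(5H)-one (racemic), via 5-lithio tetronate 9 (not isolated)
Conditions: LiN(iPr)2, THF, −78 °C; then CH2O (gas), −78 °C; NH4Cl (aq)
Reagents that add atoms: none
Why: Kinetic γ-deprotonation of methyl tetronate at C5 followed by aldol addition to formaldehyde installs the future C24.

Step 4
Reactants: 10 5-(hydroxymethyl)-4-methoxyfuran-2(5H)-one
Product: 12 4-methoxy-5-methylidenefuran-2(5H)-one, via mesylate 11 (not isolated)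
Conditions: MsCl, Et3N (3 equiv), CH2Cl2, 0 → 20 °C
Reagents that add atoms: none
Why: Mesylation and E1cB elimination through the vinylogous ester dienolate give the exocyclic olefin C23=C24, the future dienophile.

Step 5
Reactants: 13 triphenylmethanethiol; 14 chloroacetaldehyde
Product: 15 2-(tritylsulfanyl)acetaldehyde
Conditions: K2CO3, DMF/H2O, 0 °C
Reagents that add atoms: none
Why: SN2 S-alkylation of the thiolate by the α-chloro aldehyde brings in S, C18 and C19 with the thiol kept latent as its trityl sulfide.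

Step 6
Reactants: 15 2-(tritylsulfanyl)acetaldehyde; 16 nitromethane
Product: 18 (E)-(3-nitroprop-2-en-1-yl)(trityl)sulfane, via nitro alcohol 17 (not isolated)
Conditions: 16 (5 equiv), Et3N (10 mol %), THF, 0 °C; then MsCl, Et3N, CH2Cl2, −20 °C
Reagents that add atoms: none
Why: Henry addition followed by mesylation and E1cB dehydration gives the conjugated nitroalkene in its thermodynamic E geometry, with the nitromethyl carbon as a masked C20 aldehyde.

Step 7
Reactants: 19 methyl glycolate
Product: 20 methyl 2-[(triethylsilyl)oxy]acetate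
Conditions: Et3SiCl, imidazole, CH2Cl2, 0 °C
Reagents that add atoms: chlorotriethylsilane, CC[Si](Cl)(CC)CC
Why: Standard O-silylation protects the future C27 oxygen as a TES ether that can later be removed beside a TBDPS ether.

Step 8
Reactants: 20 methyl 2-[(triethylsilyl)oxy]acetate
Product: 21 (Z)-1-methoxy-1,2-bis[(triethylsilyl)oxy]ethene
Conditions: LiN(iPr)2, Et3SiCl (in situ quench), THF/DMPU, −78 → 0 °C
Reagents that add atoms: chlorotriethylsilane, CC[Si](Cl)(CC)CC
Why: Ester enolisation with internal silyl trapping gives the ketene silyl acetal, a glycolate enolate equivalent carrying C27–C28.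

Step 9
Reactants: 22 1-phenyl-1H-tetrazole-5-thiol; 23 acrolein
Product: 24 3-[(1-phenyl-1H-tetrazol-5-yl)sulfanyl]propanal
Conditions: Et3N (5 mol %), CH2Cl2, 0 °C
Reagents that add atoms: none
Why: Amine-catalysed thia-Michael addition to acrolein installs the Julia–Kocienski heteroaryl sulfide on C12 with C10 as the aldehyde.

Step 10
Reactants: 24 3-[(1-phenyl-1H-tetrazol-5-yl)sulfanyl]propanal; 25 allenylboronic acid pinacol ester
Product: 26 (S)-1-[(1-phenyl-1H-tetrazol-5-yl)sulfanyl]hex-5-yn-3-ol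
Conditions: (S)-TRIP phosphoric acid (5 mol %), 4 Å molecular sieves, toluene, −20 °C; aqueous work-up
Reagents that add atoms: none
Why: Chiral phosphoric acid-catalysed propargylboration through a closed six-membered SE2' transition state sets C10, with the catalyst enantiomer chosen to give the (S)-carbinol ((S)-TRIP by analogy with aryl aldehydes, to be confirmed by Mosher analysis).

Step 11
Reactants: 26 (S)-1-[(1-phenyl-1H-tetrazol-5-yl)sulfanyl]hex-5-yn-3-ol
Product: 27 (S)-5-({3-[(tert-butyldiphenylsilyl)oxy]hex-5-yn-1-yl}sulfanyl)-1-phenyl-1H-tetrazole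
Conditions: tBuPh2SiCl, imidazole, DMF, 20 °C
Reagents that add atoms: tert-butyl(chloro)diphenylsilane, CC(C)(C)[Si](Cl)(c1ccccc1)c1ccccc1
Why: Silylation gives a TBDPS ether that survives the acidic, Lewis acidic and basic steps up to step 26.

Step 12
Reactants: 27 (S)-5-({3-[(tert-butyldiphenylsilyl)oxy]hex-5-yn-1-yl}sulfanyl)-1-phenyl-1H-tetrazole
Product: 29 (S,E)-5-({3-[(tert-butyldiphenylsilyl)oxy]-6-iodohex-5-en-1-yl}sulfanyl)-1-phenyl-1H-tetrazole, via alkenylzirconocene chloride 28 (not isolated)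
Conditions: Cp2Zr(H)Cl, THF, 20 °C; then I2, 0 °C
Reagents that add atoms: iodine, II
Why: syn-Hydrozirconation places zirconium on the terminal alkyne carbon and iodinolysis with retention gives the (E)-iodoalkene C7=C8.

Step 13
Reactants: 29 (S,E)-5-({3-[(tert-butyldiphenylsilyl)oxy]-6-iodohex-5-en-1-yl}sulfanyl)-1-phenyl-1H-tetrazole
Product: 30 (S,E)-5-({3-[(tert-butyldiphenylsilyl)oxy]-6-iodohex-5-en-1-yl}sulfonyl)-1-phenyl-1H-tetrazole
Conditions: (NH4)6Mo7O24·4H2O (10 mol %), 30% H2O2, EtOH, 0 → 20 °C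
Reagents that add atoms: hydrogen peroxide, OO
Why: Molybdate-catalysed peroxide oxidation converts the sulfide to the sulfone while the iodoalkene and silyl ether are inert.

Step 14
Reactants: 31 (S)-5-methoxy-3-methyl-5-oxopentanoic acid
Product: 32 methyl (S)-5-hydroxy-3-methylpentanoate
Conditions: BH3·SMe2, THF, 0 °C; MeOH quench
Reagents that add atoms: none
Why: Borane reduces the carboxylic acid chemoselectively beside the methyl ester, differentiating the two ends around the chiral-pool centre C15.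

Step 15
Reactants: 32 methyl (S)-5-hydroxy-3-methylpentanoate
Product: 33 methyl (S)-3-methyl-5-oxopentanoate
Conditions: Dess–Martin periodinane, NaHCO3, CH2Cl2, 0 °C
Reagents that add atoms: none
Why: Mild oxidation of the primary alcohol gives the C13 aldehyde with no α-stereocentre to epimerise.

Step 16
Reactants: 30 (S,E)-5-({3-[(tert-butyldiphenylsilyl)oxy]-6-iodohex-5-en-1-yl}sulfonyl)-1-phenyl-1H-tetrazole; 33 methyl (S)-3-methyl-5-oxopentanoate
Product: 35 methyl (3S,5E,8R,10E)-8-[(tert-butyldiphenylsilyl)oxy]-11-iodo-3-methylundeca-5,10-dienoate, via sulfonyl carbanion 34 (not isolated)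
Conditions: KN(SiMe3)2, DME, −60 °C; then 33, −60 → 20 °C; NH4Cl (aq)
Reagents that add atoms: none
Why: Julia–Kocienski olefination (carbanion addition, Smiles rearrangement, loss of SO2 and tetrazolone) gives the (E)-C12=C13 olefin typical of phenyltetrazolyl sulfones with unbranched aldehydes.

Step 17
Reactants: 35 methyl (3S,5E,8R,10E)-8-[(tert-butyldiphenylsilyl)oxy]-11-iodo-3-methylundeca-5,10-dienoate
Product: 36 (3S,5E,8R,10E)-8-[(tert-butyldiphenylsilyl)oxy]-11-iodo-3-methylundeca-5,10-dienal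
Conditions: iBu2AlH, CH2Cl2, −78 °C; aqueous potassium sodium tartrate work-up
Reagents that add atoms: none
Why: Partial reduction of the methyl ester stops at the aldehyde because the tetrahedral aluminate is stable at −78 °C.

Step 18
Reactants: 36 (3S,5E,8R,10E)-8-[(tert-butyldiphenylsilyl)oxy]-11-iodo-3-methylundeca-5,10-dienal; 18 (E)-(3-nitroprop-2-en-1-yl)(trityl)sulfane
Product: 37 (2S,3S)-4-nitro-2-R1-3-[(tritylsulfanyl)methyl]butanal
Conditions: (R)-α,α-diphenylprolinol trimethylsilyl ether (15 mol %), 4-nitrophenol (15 mol %), 18 (1.5 equiv), toluene, 0 → 20 °C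
Reagents that add atoms: none
Why: Hayashi–Jørgensen enamine Michael addition in which the (R)-catalyst shields one face of the (E)-enamine, so C16 is set under catalyst control as the syn adduct, while the C19 centre formed here is corrected in step 21.

Step 19
Reactants: 37 (2S,3S)-4-nitro-2-R1-3-[(tritylsulfanyl)methyl]butanal
Product: 38 (3,4-cis)-2-methoxy-4-(nitromethyl)-3-R1-thiolane (both C2 anomers)
Conditions: CF3CO2H (5 vol %), MeOH/CH2Cl2 1:1, 0 → 20 °C
Reagents that add atoms: methanol, CO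
Why: Acid-mediated S-detritylation (trityl cation trapped by methanol) and intramolecular monothioacetalisation of the aldehyde close the thiolane as a five-membered O,S-acetal, after which C16 is no longer α to a carbonyl.

Step 20
Reactants: 38 (3,4-cis)-2-methoxy-4-(nitromethyl)-3-R1-thiolane; 21 (Z)-1-methoxy-1,2-bis[(triethylsilyl)oxy]ethene
Product: 39 methyl 2-[(2,3-trans,3,4-cis)-4-(nitromethyl)-3-R1-thiolan-2-yl]-2-(triethylsilyloxy)acetate (both C27 epimers)
Conditions: BF3·OEt2, 21 (3 equiv), CH2Cl2, −78 °C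
Reagents that add atoms: none
Why: The Lewis acid ionises the O,S-acetal to a cyclic thionium ion that the ketene silyl acetal captures (Mukaiyama-type alkylation) on the face opposite the two cis substituents at C16 and C19, setting C17 trans to C16.

Step 21
Reactants: 39 methyl 2-[(2,3-trans,3,4-cis)-4-(nitromethyl)-3-R1-thiolan-2-yl]-2-(triethylsilyloxy)acetate
Product: 42 methyl 2-[(2,3-trans,3,4-trans)-4-formyl-3-R1-thiolan-2-yl]-2-(triethylsilyloxy)acetate, via potassium nitronate 40 (not isolated), via cis-aldehyde 41 (not isolated)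
Conditions: KOtBu, THF, 0 °C; then TiCl3 (aq), NH4OAc buffer, 0 → 20 °C; then DBU (20 mol %), CH2Cl2, 20 °C
Reagents that add atoms: water, O
Why: Nef reaction (the nitronate is reduced by trivalent titanium to the imine, which hydrolyses to the C20 aldehyde) followed by base equilibration of the now acidic C19 centre to the thermodynamically favoured all-trans thiolane.

Step 22
Reactants: 42 methyl 2-[(2,3-trans,3,4-trans)-4-formyl-3-R1-thiolan-2-yl]-2-(triethylsilyloxy)acetate; 12 4-methoxy-5-methylidenefuran-2(5H)-one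
Product: 45 methyl 2-hydroxy-2-{(2,3-trans,3,4-trans)-4-[hydroxy(4-methoxy-5-methylidene-2-oxo-2,5-dihydrofuran-3-yl)methyl]-3-R1-thiolan-2-yl}acetate (carbinol epimers), via 3-lithio tetronate 43 (not isolated), via TES-protected carbinol 44 (not isolated)
Conditions: 12 (2 equiv), LiN(iPr)2, THF, −78 °C; then 42, −78 °C; AcOH; then HF·pyridine, pyridine, THF, 0 °C
Reagents that add atoms: none
Why: Vinylic C3-lithiation of the methylidene tetronate (no γ-hydrogen remains) and 1,2-addition to the aldehyde form C20–C21, and buffered HF then cleaves only the TES ether, the new carbinol configurations being irrelevant because both are oxidised next.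

Step 23
Reactants: 45 methyl 2-hydroxy-2-{(2,3-trans,3,4-trans)-4-[hydroxy(4-methoxy-5-methylidene-2-oxo-2,5-dihydrofuran-3-yl)methyl]-3-R1-thiolan-2-yl}acetate
Product: 46 methyl 2-[(2,3-trans,3,4-trans)-4-(4-methoxy-5-methylidene-2-oxo-2,5-dihydrofuran-3-carbonyl)-3-R1-thiolan-2-yl]-2-oxoacetate
Conditions: Dess–Martin periodinane (4 equiv), NaHCO3, CH2Cl2, 0 → 20 °C
Reagents that add atoms: none
Why: Double Dess–Martin oxidation, which tolerates the thioether, gives the 3-acyl tetronate and the α-keto ester at once, and C17 and C19, now both epimerisable, rest in the all-trans thermodynamic arrangement.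

Step 24
Reactants: 46 methyl 2-[(2,3-trans,3,4-trans)-4-(4-methoxy-5-methylidene-2-oxo-2,5-dihydrofuran-3-carbonyl)-3-R1-thiolan-2-yl]-2-oxoacetate; 6 tributyl[(1E,4E,6E)-6-methylocta-1,4,6-trien-1-yl]stannane
Product: 47 methyl 2-[(2,3-trans,3,4-trans)-4-(4-methoxy-5-methylidene-2-oxo-2,5-dihydrofuran-3-carbonyl)-3-R2-thiolan-2-yl]-2-oxoacetate
Conditions: Pd2(dba)3 (5 mol %), AsPh3 (20 mol %), DMF, 20 °C, dark
Reagents that add atoms: none
Why: Stille coupling with retention at both sp2 carbons forms C6–C7 and the (E,E)-diene under neutral conditions at room temperature, so the skipped tetraene appears only one step before it is consumed.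

Step 25
Reactants: 47 methyl 2-[(2,3-trans,3,4-trans)-4-(4-methoxy-5-methylidene-2-oxo-2,5-dihydrofuran-3-carbonyl)-3-R2-thiolan-2-yl]-2-oxoacetate
Product: 48 C10 TBDPS ether/tetronate 4-O-methyl ether/methyl ester of the target macrocycle
Conditions: La(OTf)3 (20 mol %), BHT, toluene (0.5 mM), 100 °C
Reagents that add atoms: none
Why: Proposed new method: macrocyclising intramolecular Diels–Alder reaction in which the electron-poor exocyclic olefin C23=C24 (further activated by chelation of the 1,3-dicarbonyl unit) adds suprafacially to the s-cis terminal diene C25=C1–C2=C3 in the electronically preferred para sense (bonds C24–C25 and C23–C3); the carbonyl-exo transition state typical of α-methylidene lactone dienophiles puts the ring oxygen cis to C4 and to the C25 methyl, the trisubstituted terminal diene is more electron-rich than the internal C5–C8 diene, and the π-face is chosen by the resident thiolane, C10 and C15 centres through the 19-membered transition state (unproven, diastereomers separable); the closest known reaction type is the intramolecular Diels–Alder macrocyclisation of an acyl methylidene tetronate that forms the 11-membered abyssomicin ring.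

Step 26
Reactants: 48 C10 TBDPS ether/tetronate 4-O-methyl ether/methyl ester of the target macrocycle
Product: 49 tetronate 4-O-methyl ether/methyl ester of the target
Conditions: HF·pyridine, pyridine, THF, 0 → 20 °C
Reagents that add atoms: none
Why: Fluoride-mediated cleavage of the silyl ether frees the C10 hydroxyl without touching the vinylogous ester, the keto ester or the dienes.

Step 27
Reactants: 49 tetronate 4-O-methyl ether/methyl ester of the target
Product: 51 CNP0224658.3 (target), via tetronic acid methyl ester 50 (not isolated)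
Conditions: LiCl, DMSO, 50 °C; then LiOH, THF/H2O, 0 °C; then 1 M HCl to pH 2
Reagents that add atoms: lithium hydroxide, [Li+].[OH-]
Why: SN2 demethylation of the vinylogous methyl ester by chloride followed by saponification of the highly electrophilic α-keto ester gives the free tetronic acid and keto acid, and C17, epimerisable under these conditions, stays in the favoured trans arrangement.

## Compound list

1 | (E)-2-methylbut-2-enal | C/C=C(\C)C=O | starting material
2 | vinylmagnesium bromide | C=C[Mg]Br | starting material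
3 | bromomagnesium (E)-4-methylhexa-1,4-dien-3-olate (racemic) | C/C=C(\C)C(O[Mg]Br)C=C | intermediate
4 | (E)-4-methylhexa-1,4-dien-3-yl methyl carbonate (racemic) | C/C=C(\C)C(OC(=O)OC)C=C | intermediate
5 | (E)-1,2-bis(tributylstannyl)ethene | CCCC[Sn](CCCC)(CCCC)/C=C/[Sn](CCCC)(CCCC)CCCC | starting material
6 | tributyl[(1E,4E,6E)-6-methylocta-1,4,6-trien-1-yl]stannane | C/C=C(\C)/C=C/C/C=C/[Sn](CCCC)(CCCC)CCCC | intermediate
7 | 4-methoxyfuran-2(5H)-one (methyl tetronate) | COC1=CC(=O)OC1 | starting material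
8 | formaldehyde (gas, cracked from paraformaldehyde) | C=O | starting material
9 | 5-lithio-4-methoxyfuran-2(5H)-one | COC1=CC(=O)OC1[Li] | intermediate
10 | 5-(hydroxymethyl)-4-methoxyfuran-2(5H)-one (racemic) | COC1=CC(=O)OC1CO | intermediate
11 | (3-methoxy-5-oxo-2,5-dihydrofuran-2-yl)methyl methanesulfonate | COC1=CC(=O)OC1COS(C)(=O)=O | intermediate
12 | 4-methoxy-5-methylidenefuran-2(5H)-one | COC1=CC(=O)OC1=C | intermediate
13 | triphenylmethanethiol | SC(c1ccccc1)(c1ccccc1)c1ccccc1 | starting material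
14 | chloroacetaldehyde (50% aqueous) | ClCC=O | starting material
15 | 2-(tritylsulfanyl)acetaldehyde | O=CCSC(c1ccccc1)(c1ccccc1)c1ccccc1 | intermediate
16 | nitromethane | C[N+](=O)[O-] | starting material
17 | 1-nitro-3-(tritylsulfanyl)propan-2-ol (racemic) | OC(CSC(c1ccccc1)(c1ccccc1)c1ccccc1)C[N+](=O)[O-] | intermediate
18 | (E)-(3-nitroprop-2-en-1-yl)(trityl)sulfane | [O-][N+](=O)/C=C/CSC(c1ccccc1)(c1ccccc1)c1ccccc1 | intermediate
19 | methyl glycolate | COC(=O)CO | starting material
20 | methyl 2-[(triethylsilyl)oxy]acetate | COC(=O)CO[Si](CC)(CC)CC | intermediate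
21 | (Z)-1-methoxy-1,2-bis[(triethylsilyl)oxy]ethene | CO/C(O[Si](CC)(CC)CC)=C/O[Si](CC)(CC)CC | intermediate
22 | 1-phenyl-1H-tetrazole-5-thiol | Sc1nnnn1-c1ccccc1 | starting material
23 | acrolein | C=CC=O | starting material
24 | 3-[(1-phenyl-1H-tetrazol-5-yl)sulfanyl]propanal | O=CCCSc1nnnn1-c1ccccc1 | intermediate
25 | allenylboronic acid pinacol ester | C=C=CB1OC(C)(C)C(C)(C)O1 | starting material
26 | (S)-1-[(1-phenyl-1H-tetrazol-5-yl)sulfanyl]hex-5-yn-3-ol | C#CC[C@H](O)CCSc1nnnn1-c1ccccc1 | intermediate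
27 | (S)-5-({3-[(tert-butyldiphenylsilyl)oxy]hex-5-yn-1-yl}sulfanyl)-1-phenyl-1H-tetrazole | C#CC[C@H](O[Si](c1ccccc1)(c1ccccc1)C(C)(C)C)CCSc1nnnn1-c1ccccc1 | intermediate
28 | chlorobis(cyclopentadienyl)[(S,E)-4-[(tert-butyldiphenylsilyl)oxy]-6-[(1-phenyl-1H-tetrazol-5-yl)sulfanyl]hex-1-en-1-yl]zirconium | Cl[Zr](/C=C/C[C@H](O[Si](c1ccccc1)(c1ccccc1)C(C)(C)C)CCSc1nnnn1-c1ccccc1)(C1C=CC=C1)C1C=CC=C1 | intermediate
29 | (S,E)-5-({3-[(tert-butyldiphenylsilyl)oxy]-6-iodohex-5-en-1-yl}sulfanyl)-1-phenyl-1H-tetrazole | I/C=C/C[C@H](O[Si](c1ccccc1)(c1ccccc1)C(C)(C)C)CCSc1nnnn1-c1ccccc1 | intermediate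
30 | (S,E)-5-({3-[(tert-butyldiphenylsilyl)oxy]-6-iodohex-5-en-1-yl}sulfonyl)-1-phenyl-1H-tetrazole | I/C=C/C[C@H](O[Si](c1ccccc1)(c1ccccc1)C(C)(C)C)CCS(=O)(=O)c1nnnn1-c1ccccc1 | intermediate
31 | (S)-5-methoxy-3-methyl-5-oxopentanoic acid | OC(=O)C[C@H](C)CC(=O)OC | starting material
32 | methyl (S)-5-hydroxy-3-methylpentanoate | OCC[C@H](C)CC(=O)OC | intermediate
33 | methyl (S)-3-methyl-5-oxopentanoate | O=CC[C@H](C)CC(=O)OC | intermediate
34 | potassium α-sulfonyl carbanion of 30 | [K+].I/C=C/C[C@H](O[Si](c1ccccc1)(c1ccccc1)C(C)(C)C)C[CH-]S(=O)(=O)c1nnnn1-c1ccccc1 | intermediate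
35 | methyl (3S,5E,8R,10E)-8-[(tert-butyldiphenylsilyl)oxy]-11-iodo-3-methylundeca-5,10-dienoate | COC(=O)C[C@@H](C)C/C=C/C[C@@H](O[Si](c1ccccc1)(c1ccccc1)C(C)(C)C)C/C=C/I | intermediate
36 | (3S,5E,8R,10E)-8-[(tert-butyldiphenylsilyl)oxy]-11-iodo-3-methylundeca-5,10-dienal | O=CC[C@@H](C)C/C=C/C[C@@H](O[Si](c1ccccc1)(c1ccccc1)C(C)(C)C)C/C=C/I | intermediate
37 | (2S,3S)-4-nitro-2-R1-3-[(tritylsulfanyl)methyl]butanal | O=C[C@H]([C@H](CSC(c1ccccc1)(c1ccccc1)c1ccccc1)C[N+](=O)[O-])[C@@H](C)C/C=C/C[C@@H](O[Si](c1ccccc1)(c1ccccc1)C(C)(C)C)C/C=C/I | intermediate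
38 | (3,4-cis)-2-methoxy-4-(nitromethyl)-3-R1-thiolane, both C2 anomers, ring C3 configured as C16 of the target | COC1SC[C@H](C[N+](=O)[O-])[C@@H]1[C@@H](C)C/C=C/C[C@@H](O[Si](c1ccccc1)(c1ccccc1)C(C)(C)C)C/C=C/I | intermediate
39 | methyl 2-[(2,3-trans,3,4-cis)-4-(nitromethyl)-3-R1-thiolan-2-yl]-2-(triethylsilyloxy)acetate, both C27 epimers | COC(=O)C(O[Si](CC)(CC)CC)[C@H]1SC[C@H](C[N+](=O)[O-])[C@@H]1[C@@H](C)C/C=C/C[C@@H](O[Si](c1ccccc1)(c1ccccc1)C(C)(C)C)C/C=C/I | intermediate
40 | potassium nitronate of 39 | COC(=O)C(O[Si](CC)(CC)CC)[C@H]1SC[C@H](C=[N+]([O-])[O-])[C@@H]1[C@@H](C)C/C=C/C[C@@H](O[Si](c1ccccc1)(c1ccccc1)C(C)(C)C)C/C=C/I.[K+] | intermediate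
41 | methyl 2-[(2,3-trans,3,4-cis)-4-formyl-3-R1-thiolan-2-yl]-2-(triethylsilyloxy)acetate | COC(=O)C(O[Si](CC)(CC)CC)[C@H]1SC[C@H](C=O)[C@@H]1[C@@H](C)C/C=C/C[C@@H](O[Si](c1ccccc1)(c1ccccc1)C(C)(C)C)C/C=C/I | intermediate
42 | methyl 2-[(2,3-trans,3,4-trans)-4-formyl-3-R1-thiolan-2-yl]-2-(triethylsilyloxy)acetate | COC(=O)C(O[Si](CC)(CC)CC)[C@H]1SC[C@@H](C=O)[C@@H]1[C@@H](C)C/C=C/C[C@@H](O[Si](c1ccccc1)(c1ccccc1)C(C)(C)C)C/C=C/I | intermediate
43 | 3-lithio-4-methoxy-5-methylidenefuran-2(5H)-one | [Li]C1=C(OC)C(=C)OC1=O | intermediate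
44 | methyl 2-{(2,3-trans,3,4-trans)-4-[hydroxy(4-methoxy-5-methylidene-2-oxo-2,5-dihydrofuran-3-yl)methyl]-3-R1-thiolan-2-yl}-2-(triethylsilyloxy)acetate | COC(=O)C(O[Si](CC)(CC)CC)[C@H]1SC[C@@H](C(O)C2=C(OC)C(=C)OC2=O)[C@@H]1[C@@H](C)C/C=C/C[C@@H](O[Si](c1ccccc1)(c1ccccc1)C(C)(C)C)C/C=C/I | intermediate
45 | methyl 2-hydroxy-2-{(2,3-trans,3,4-trans)-4-[hydroxy(4-methoxy-5-methylidene-2-oxo-2,5-dihydrofuran-3-yl)methyl]-3-R1-thiolan-2-yl}acetate | COC(=O)C(O)[C@H]1SC[C@@H](C(O)C2=C(OC)C(=C)OC2=O)[C@@H]1[C@@H](C)C/C=C/C[C@@H](O[Si](c1ccccc1)(c1ccccc1)C(C)(C)C)C/C=C/I | intermediate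
46 | methyl 2-[(2,3-trans,3,4-trans)-4-(4-methoxy-5-methylidene-2-oxo-2,5-dihydrofuran-3-carbonyl)-3-R1-thiolan-2-yl]-2-oxoacetate | COC(=O)C(=O)[C@H]1SC[C@@H](C(=O)C2=C(OC)C(=C)OC2=O)[C@@H]1[C@@H](C)C/C=C/C[C@@H](O[Si](c1ccccc1)(c1ccccc1)C(C)(C)C)C/C=C/I | intermediate
47 | methyl 2-[(2,3-trans,3,4-trans)-4-(4-methoxy-5-methylidene-2-oxo-2,5-dihydrofuran-3-carbonyl)-3-R2-thiolan-2-yl]-2-oxoacetate | COC(=O)C(=O)[C@H]1SC[C@@H](C(=O)C2=C(OC)C(=C)OC2=O)[C@@H]1[C@@H](C)C/C=C/C[C@@H](O[Si](c1ccccc1)(c1ccccc1)C(C)(C)C)C/C=C/C=C/C/C=C/C(C)=C/C | intermediate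
48 | target macrocycle as its C10 TBDPS ether, tetronate 4-O-methyl ether and methyl α-keto ester | CC1=C[C@H]2C/C=C/C=C/C[C@H](O[Si](c4ccccc4)(c4ccccc4)C(C)(C)C)C/C=C/C[C@H](C)[C@@H]3[C@@H](C(=O)C(=O)OC)SC[C@H]3C(=O)C3=C(OC)[C@@]2(C[C@H]1C)OC3=O | intermediate
49 | target as its tetronate 4-O-methyl ether and methyl α-keto ester | CC1=C[C@H]2C/C=C/C=C/C[C@H](O)C/C=C/C[C@H](C)[C@@H]3[C@@H](C(=O)C(=O)OC)SC[C@H]3C(=O)C3=C(OC)[C@@]2(C[C@H]1C)OC3=O | intermediate
50 | target as its methyl α-keto ester | CC1=C[C@H]2C/C=C/C=C/C[C@H](O)C/C=C/C[C@H](C)[C@@H]3[C@@H](C(=O)C(=O)OC)SC[C@H]3C(=O)C3=C(O)[C@@]2(C[C@H]1C)OC3=O | intermediate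
51 | CNP0224658.3 | CC1=C[C@H]2C/C=C/C=C/C[C@H](O)C/C=C/C[C@H](C)[C@@H]3[C@@H](C(=O)C(=O)O)SC[C@H]3C(=O)C3=C(O)[C@@]2(C[C@H]1C)OC3=O | target

## Step count and risks

Total step count: 27. Longest linear sequence: 17 steps (steps 9–13, then 16–27).

Step 25 is the most likely to fail. The π-facial selectivity of the 19-membered cycloaddition rests only on remote stereocentres, the internal C5–C8 diene can compete, and the rate at high dilution may be low. The fallback sets out from 46 and 6 and runs the cycloaddition bimolecularly, with the concentrated partners heated at 60 °C in toluene or activated by MgBr2·OEt2. This gives the spirocyclic iodoalkene–alkenylstannane cycloadduct F1 with the same exo, para sense; its two π-facial isomers are separated, or the face is dictated by a chiral Lewis acid bound to the 1,3-dicarbonyl unit. The C5–C8 diene does not yet exist when the dienophile is consumed. The ring is then closed at C6–C7 by an intramolecular Stille coupling (Pd2(dba)3, AsPh3, DMF, 1 mM), and the route is rejoined at 48.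

Step 20 is the second risk. The thionium ion can lose the C16 proton to give a dihydrothiophene, which would erode the C16 configuration; it can also be trapped by the C12=C13 olefin. The fallback sets out from 37 and forms the C17–S bond instead of the C17–C27 bond. Horner–Wadsworth–Emmons olefination of the aldehyde with methyl 2-(dimethoxyphosphoryl)-2-(triethylsilyloxy)acetate and LiN(SiMe3)2 gives the 2-silyloxy enoate F2. AgNO3/pyridine in methanol, then dithiothreitol, releases the thiol F3. Catalytic Et3N then closes the ring by a reversible 5-exo-trig thia-Michael addition, which places C17 trans to C16 without any cation next to C16, and the route is rejoined at 39.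

Step 24 is the third risk. Compound 46 carries the very electrophilic acyl methylidene tetronate while palladium, arsine and tin residues are present, and the product can begin to cyclise unselectively. The fallback sets out from 42 and inverts the order. Stille coupling of 42 with 6 gives the tetraene aldehyde F4; addition of 43 gives the TES-protected carbinol F5; HF·pyridine gives the diol F6. Dess–Martin oxidation then rejoins the route at 47, so the dienophile is unveiled only in the step before the cycloaddition.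

## Further compounds

F1 | step 25 | intermolecular cycloadduct: 46 in which the tetronate C5 is the spiro carbon of a 3,4-dimethylcyclohex-3-ene bearing a (E)-3-(tributylstannyl)prop-2-en-1-yl group at the ring carbon next to the spiro centre, configured as C3, C23 and C25 of the target | COC(=O)C(=O)[C@H]1SC[C@@H](C(=O)C2=C(OC)[C@@]3(C[C@@H](C)C(C)=C[C@H]3C/C=C/[Sn](CCCC)(CCCC)CCCC)OC2=O)[C@@H]1[C@@H](C)C/C=C/C[C@@H](O[Si](c1ccccc1)(c1ccccc1)C(C)(C)C)C/C=C/I
F2 | step 20 | methyl (4R,5S)-6-nitro-4-R1-2-(triethylsilyloxy)-5-[(tritylsulfanyl)methyl]hex-2-enoate (E/Z mixture) | COC(=O)C(O[Si](CC)(CC)CC)=C[C@H]([C@H](CSC(c1ccccc1)(c1ccccc1)c1ccccc1)C[N+](=O)[O-])[C@@H](C)C/C=C/C[C@@H](O[Si](c1ccccc1)(c1ccccc1)C(C)(C)C)C/C=C/I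
F3 | step 20 | methyl 6-nitro-4-R1-5-(sulfanylmethyl)-2-(triethylsilyloxy)hex-2-enoate (free thiol of F2) | COC(=O)C(O[Si](CC)(CC)CC)=C[C@H]([C@H](CS)C[N+](=O)[O-])[C@@H](C)C/C=C/C[C@@H](O[Si](c1ccccc1)(c1ccccc1)C(C)(C)C)C/C=C/I
F4 | step 24 | methyl 2-[(2,3-trans,3,4-trans)-4-formyl-3-R2-thiolan-2-yl]-2-(triethylsilyloxy)acetate | COC(=O)C(O[Si](CC)(CC)CC)[C@H]1SC[C@@H](C=O)[C@@H]1[C@@H](C)C/C=C/C[C@@H](O[Si](c1ccccc1)(c1ccccc1)C(C)(C)C)C/C=C/C=C/C/C=C/C(C)=C/C
F5 | step 24 | methyl 2-{(2,3-trans,3,4-trans)-4-[hydroxy(4-methoxy-5-methylidene-2-oxo-2,5-dihydrofuran-3-yl)methyl]-3-R2-thiolan-2-yl}-2-(triethylsilyloxy)acetate | COC(=O)C(O[Si](CC)(CC)CC)[C@H]1SC[C@@H](C(O)C2=C(OC)C(=C)OC2=O)[C@@H]1[C@@H](C)C/C=C/C[C@@H](O[Si](c1ccccc1)(c1ccccc1)C(C)(C)C)C/C=C/C=C/C/C=C/C(C)=C/C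
F6 | step 24 | methyl 2-hydroxy-2-{(2,3-trans,3,4-trans)-4-[hydroxy(4-methoxy-5-methylidene-2-oxo-2,5-dihydrofuran-3-yl)methyl]-3-R2-thiolan-2-yl}acetate | COC(=O)C(O)[C@H]1SC[C@@H](C(O)C2=C(OC)C(=C)OC2=O)[C@@H]1[C@@H](C)C/C=C/C[C@@H](O[Si](c1ccccc1)(c1ccccc1)C(C)(C)C)C/C=C/C=C/C/C=C/C(C)=C/C
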